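Everything rests on unfolding rings A and B. The feature exploited is the trans-decalin itself. Gem-dimethyl C4, ring-fusion C5-H and C10-CH3, and the C8=C9 alkene together are an (E)-geranyl chain (C1 to C6, C10) joined at C6-C7 to a four-carbon acetoacetate unit (C7, C8, C9, C11). One chiral-acid-triggered cascade forms C4-C5 and C9-C10, closes both rings, sets C5 and C10, and leaves oxygen on C8 and the ester on C9 as unambiguous handles. Its precursor is acyclic methyl (6E)-7,11-dimethyl-3-oxododeca-6,10-dienoate, one step from two bulk chemicals. The side chain follows by C12-C13 B-alkyl Suzuki coupling, C16-C17 Sonogashira coupling and Z-selective alkyne semi-reduction.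

Key step: step 2

Atom labels: C1 to C10 are the decalin carbons (C4 carries the two methyl groups, C5 is the ring-fusion CH, C10 is the methyl-bearing ring fusion, and C8=C9 is the ring alkene). C11 to C16 run outward from C9. C13a is the CH2OH carbon on C13. C17 to C20 are the lactone carbons (C19 carbonyl, C20 OCH2).

Shorthand: "decalinyl" stands for (4aS,8aS)-2,5,5,8a-tetramethyl-3,4,4a,5,6,7,8,8a-octahydronaphthalen-1-yl (trans-fused, 5S,10S in the labels above).

Assumption: the sense of induction of the chiral acid in step 2 cannot be deduced from the substrate, so the (S,S) antipode is written and its mirror image is used should the opposite sense be found.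

Step 1
Reactants: 1 geranyl bromide; 2 methyl acetoacetate
Product: 4 methyl (6E)-7,11-dimethyl-3-oxododeca-6,10-dienoate, via acetoacetate dianion 3 (not isolated)
Conditions: NaH, THF, 0 °C; n-BuLi, 0 °C; then 1, 0 °C to rt; aq HCl quench
Reagents that add atoms: none
Why: Gamma-alkylation of an acetoacetate dianion: the terminal carbanion C7 is far more nucleophilic than the stabilised C9 site and displaces the primary allylic bromide at C6 by SN2, which leaves the E geometry of C5=C10 untouched.

Step 2
Reactants: 4 methyl (6E)-7,11-dimethyl-3-oxododeca-6,10-dienoate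
Product: 5 methyl (4aS,8aS)-2-hydroxy-5,5,8a-trimethyl-3,4,4a,5,6,7,8,8a-octahydronaphthalene-1-carboxylate (trans-fused bicyclic keto ester shown as its enol)
Conditions: (S,S)-imidodiphosphorimidate acid HN[P(=NSO2CF3)(O2Ar*)]2 with O2Ar* = (S)-3,3'-bis[3,5-bis(trifluoromethyl)phenyl]-1,1'-binaphthalene-2,2'-diolate (5 mol %), (CF3)3COH, 0 °C
Reagents that add atoms: none
Why: Proposed new method: the confined acid, helped by the hydrogen-bond network of the fluorinated alcohol, puts its proton on C3 while the C5=C10 alkene attacks the developing tertiary C4 cation through C5 (ring A, 6-endo-trig) and the enol tautomer of the keto ester attacks the resulting tertiary C10 cation through C9 (ring B, 6-endo with both enol carbons C8 and C9 inside the new ring), after which the enol O-H proton returns to the counteranion and the acid turns over. The closest known reaction types are the racemic SnCl4-promoted bicyclization of polyene beta-keto esters and the enantioselective proton-initiated polyene cyclizations with BINOL-derived chiral acids that end on oxygen or arene nucleophiles; an enol carbon terminator under a chiral proton donor has not been shown. Since C3 and C4 are not stereogenic in 5, the enantiodetermining event is the choice of the C5=C10 face that bonds to C4, and the chiral pocket makes it by accepting only one of the two mirror-image chair-chair folds, which sets C5 as S. C10 (S) is then set by the substrate, because anti addition of C4 and C9 across the E alkene in the chair-chair array places H5 and the C10 methyl group trans. The step needs initiation at C3=C4 and not at C5=C10, which the more exposed and more electron-rich isopropylidene end secures (C5=C10 feels the electron-poor keto ester), and it needs C-capture and not O-capture at C10, which is secured because an O-closed tertiary enol ether or a monocyclic alkene is re-ionised by the same acid to the C10 cation with C5 intact whereas the C9-C10 bond is irreversible. A metal-free acid is preferred because the chelating keto ester would strip SnCl4 from a BINOL ether and open the racemic channel, and a silyl enol ether is not used as terminator because a chiral proton donor would protonate it before the alkene.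

Step 3
Reactants: 5 methyl (4aS,8aS)-2-hydroxy-5,5,8a-trimethyl-3,4,4a,5,6,7,8,8a-octahydronaphthalene-1-carboxylate
Product: 7 methyl (4aS,8aS)-5,5,8a-trimethyl-2-(trifluoromethylsulfonyloxy)-3,4,4a,5,6,7,8,8a-octahydronaphthalene-1-carboxylate, via sodium enolate 6 (not isolated)
Conditions: NaH, THF, 0 °C; PhNTf2, 0 °C to rt; dilute HCl wash
Reagents that add atoms: N-phenylbis(trifluoromethanesulfonimide), O=S(=O)(N(c1ccccc1)S(=O)(=O)C(F)(F)F)C(F)(F)F
Why: Enol triflate formation by O-sulfonylation of a beta-keto ester enolate: the only stabilised enolate is C8=C9, so the leaving group lands on C8 and the alkene position is fixed, while C5 and C10 carry no acidic hydrogen and cannot epimerise.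

Step 4
Reactants: 7 enol triflate
Product: 8 methyl (4aS,8aS)-2,5,5,8a-tetramethyl-3,4,4a,5,6,7,8,8a-octahydronaphthalene-1-carboxylate
Conditions: MeMgBr, Fe(acac)3 (5 mol %), THF/NMP, -30 to 0 °C
Reagents that add atoms: methylmagnesium bromide, C[Mg]Br
Why: Iron-catalysed Kumada-type cross-coupling of an alkenyl triflate with a methyl Grignard reagent, which at low temperature is much faster than addition to the hindered C11 ester and replaces the triflate on C8 by methyl without moving the alkene.

Step 5
Reactants: 8 methyl (4aS,8aS)-2,5,5,8a-tetramethyl-3,4,4a,5,6,7,8,8a-octahydronaphthalene-1-carboxylate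
Product: 9 (decalinyl)methanol
Conditions: LiAlH4, Et2O, 0 °C to rt; aqueous work-up
Reagents that add atoms: none
Why: Hydride reduction of an ester: the tetrasubstituted enoate is twisted out of conjugation and offers no accessible beta carbon, so LiAlH4 should attack only C11 and give the allylic alcohol.

Step 6
Reactants: 9 (decalinyl)methanol
Product: 10 (4aS,8aS)-2,5,5,8a-tetramethyl-3,4,4a,5,6,7,8,8a-octahydronaphthalene-1-carbaldehyde
Conditions: activated MnO2, CH2Cl2, rt
Reagents that add atoms: none
Why: Selective allylic alcohol oxidation on the MnO2 surface, which stops at the aldehyde and leaves the C8=C9 alkene in place.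

Step 7
Reactants: 10 (4aS,8aS)-2,5,5,8a-tetramethyl-3,4,4a,5,6,7,8,8a-octahydronaphthalene-1-carbaldehyde
Product: 11 (4aS,8aS)-1-ethenyl-2,5,5,8a-tetramethyl-3,4,4a,5,6,7,8,8a-octahydronaphthalene
Conditions: Ph3PCH3Br, KOt-Bu, THF, 0 °C to rt
Reagents that add atoms: methyltriphenylphosphonium bromide, C[P+](c1ccccc1)(c1ccccc1)c1ccccc1.[Br-]
Why: Wittig methylenation with the small unstabilised ylide Ph3P=CH2, which reaches even flanked enals of the cyclocitral type, adds C12 and cannot epimerise any centre because 10 has no alpha hydrogen.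

Step 8
Reactants: 12 ethynyl(triisopropyl)silane
Product: 14 3-(triisopropylsilyl)prop-2-ynal, via lithium acetylide 13 (not isolated)
Conditions: n-BuLi, THF, -78 °C; DMF, -78 to 0 °C; cold aq HCl quench
Reagents that add atoms: N,N-dimethylformamide, CN(C)C=O
Why: Formylation of a lithium acetylide with DMF, the tetrahedral adduct collapsing to the ynal only on the acidic quench so that no second addition occurs.

Step 9
Reactants: 14 3-(triisopropylsilyl)prop-2-ynal; 15 ethyl (triphenylphosphoranylidene)acetate
Product: 17 ethyl (2Z)-2-iodo-5-(triisopropylsilyl)pent-2-en-4-ynoate, via iodo ylide 16 (not isolated)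
Conditions: 15, NIS, CH2Cl2, -20 °C; then 14, -20 °C to rt
Reagents that add atoms: N-iodosuccinimide, O=C1CCC(=O)N1I
Why: Wittig olefination with a stabilised alpha-iodo ylide, made in the flask by electrophilic iodination of 15 and deprotonation by the succinimide anion; as with other alpha-substituted stabilised ylides the ester should end up trans to the alkynyl group, which is the Z iodoalkene with iodine cis to C15.

Step 10
Reactants: 17 ethyl (2Z)-2-iodo-5-(triisopropylsilyl)pent-2-en-4-ynoate
Product: 18 (2Z)-2-iodo-5-(triisopropylsilyl)pent-2-en-4-yn-1-ol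
Conditions: DIBAL-H, CH2Cl2, -78 to -20 °C; aqueous work-up
Reagents that add atoms: none
Why: 1,2-Reduction of an enoate with DIBAL-H, which at low temperature leaves the C-I bond, the silylalkyne and the alkene geometry alone.

Step 11
Reactants: 11 (4aS,8aS)-1-ethenyl-2,5,5,8a-tetramethyl-3,4,4a,5,6,7,8,8a-octahydronaphthalene; 18 (2Z)-2-iodo-5-(triisopropylsilyl)pent-2-en-4-yn-1-ol
Product: 20 (2E)-2-[2-(decalinyl)ethyl]-5-(triisopropylsilyl)pent-2-en-4-yn-1-ol, via B-alkyl borane 19 (not isolated)
Conditions: 11, 9-BBN, THF, rt; then 18, PdCl2(dppf) (5 mol %), AsPh3 (10 mol %), Cs2CO3, DMF/H2O, rt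
Reagents that add atoms: none
Why: Hydroboration followed by B-alkyl Suzuki-Miyaura coupling: 9-BBN adds only to the monosubstituted C11=C12 alkene with boron on the terminal C12 (the tetrasubstituted C8=C9 alkene is inert), and oxidative addition to zerovalent palladium and reductive elimination keep the alkene geometry, so C12 takes the place of iodine cis to C15 and the C13=C14 alkene is E.

Step 12
Reactants: 20 (2E)-2-[2-(decalinyl)ethyl]-5-(triisopropylsilyl)pent-2-en-4-yn-1-ol
Product: 21 (2E)-2-[2-(decalinyl)ethyl]pent-2-en-4-yn-1-ol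
Conditions: TBAF, wet THF, 0 °C to rt
Reagents that add atoms: none
Why: Fluoride-induced protodesilylation of a silylalkyne, which touches neither the free alcohol nor the alkenes.

Step 13
Reactants: 21 (2E)-2-[2-(decalinyl)ethyl]pent-2-en-4-yn-1-ol; 22 4-bromofuran-2(5H)-one
Product: 23 4-[(3E)-6-(decalinyl)-4-(hydroxymethyl)hex-3-en-1-yn-1-yl]furan-2(5H)-one
Conditions: PdCl2(PPh3)2 (5 mol %), CuI (10 mol %), Et3N, THF, rt
Reagents that add atoms: none
Why: Sonogashira coupling of a terminal alkyne with an electron-poor beta-bromo enoate, whose fast oxidative addition allows room temperature and a mild amine base that spare the lactone and the free alcohol.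

Step 14
Reactants: 23 4-[(3E)-6-(decalinyl)-4-(hydroxymethyl)hex-3-en-1-yn-1-yl]furan-2(5H)-one
Product: 24 4-[(1Z,3E)-6-(decalinyl)-4-(hydroxymethyl)hexa-1,3-dien-1-yl]furan-2(5H)-one (CNP0232848.4)
Conditions: pre-formed Zn(Cu/Ag) couple (from Zn dust, Cu(OAc)2, AgNO3), MeOH/H2O, rt, dark
Reagents that add atoms: none
Why: Semi-reduction of a conjugated alkyne with activated zinc in a protic medium: both hydrogens are delivered to the same face of the surface-bound alkyne, which sets C15=C16 as Z, and the reagent acts on conjugated triple bonds only, so the C8=C9 and C13=C14 alkenes and the butenolide should survive.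

Compound list
1 | geranyl bromide, (2E)-1-bromo-3,7-dimethylocta-2,6-diene | BrC/C=C(\C)CCC=C(C)C | starting material
2 | methyl acetoacetate | COC(=O)CC(C)=O | starting material
3 | sodium lithium dianion of methyl acetoacetate | [Na+].[Li+].[CH2-]C(=O)[CH-]C(=O)OC | intermediate
4 | methyl (6E)-7,11-dimethyl-3-oxododeca-6,10-dienoate | COC(=O)CC(=O)CC/C=C(\C)CCC=C(C)C | intermediate
5 | methyl (4aS,8aS)-2-hydroxy-5,5,8a-trimethyl-3,4,4a,5,6,7,8,8a-octahydronaphthalene-1-carboxylate (enol form of the trans-fused keto ester) | OC1=C(C(=O)OC)[C@@]2(C)CCCC(C)(C)[C@@H]2CC1 | intermediate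
6 | sodium enolate of 5 | [Na+].[O-]C1=C(C(=O)OC)[C@@]2(C)CCCC(C)(C)[C@@H]2CC1 | intermediate
7 | methyl (4aS,8aS)-5,5,8a-trimethyl-2-(trifluoromethylsulfonyloxy)-3,4,4a,5,6,7,8,8a-octahydronaphthalene-1-carboxylate | O=S(=O)(OC1=C(C(=O)OC)[C@@]2(C)CCCC(C)(C)[C@@H]2CC1)C(F)(F)F | intermediate
8 | methyl (4aS,8aS)-2,5,5,8a-tetramethyl-3,4,4a,5,6,7,8,8a-octahydronaphthalene-1-carboxylate | CC1=C(C(=O)OC)[C@@]2(C)CCCC(C)(C)[C@@H]2CC1 | intermediate
9 | [(4aS,8aS)-2,5,5,8a-tetramethyl-3,4,4a,5,6,7,8,8a-octahydronaphthalen-1-yl]methanol | CC1=C(CO)[C@@]2(C)CCCC(C)(C)[C@@H]2CC1 | intermediate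
10 | (4aS,8aS)-2,5,5,8a-tetramethyl-3,4,4a,5,6,7,8,8a-octahydronaphthalene-1-carbaldehyde | CC1=C(C=O)[C@@]2(C)CCCC(C)(C)[C@@H]2CC1 | intermediate
11 | (4aS,8aS)-1-ethenyl-2,5,5,8a-tetramethyl-3,4,4a,5,6,7,8,8a-octahydronaphthalene | CC1=C(C=C)[C@@]2(C)CCCC(C)(C)[C@@H]2CC1 | intermediate
12 | ethynyl(triisopropyl)silane | C#C[Si](C(C)C)(C(C)C)C(C)C | starting material
13 | lithium (triisopropylsilyl)acetylide | [Li+].[C-]#C[Si](C(C)C)(C(C)C)C(C)C | intermediate
14 | 3-(triisopropylsilyl)prop-2-ynal | O=CC#C[Si](C(C)C)(C(C)C)C(C)C | intermediate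
15 | ethyl (triphenylphosphoranylidene)acetate | CCOC(=O)C=P(c1ccccc1)(c1ccccc1)c1ccccc1 | starting material
16 | ethyl iodo(triphenylphosphoranylidene)acetate | CCOC(=O)C(I)=P(c1ccccc1)(c1ccccc1)c1ccccc1 | intermediate
17 | ethyl (2Z)-2-iodo-5-(triisopropylsilyl)pent-2-en-4-ynoate | CCOC(=O)/C(I)=C/C#C[Si](C(C)C)(C(C)C)C(C)C | intermediate
18 | (2Z)-2-iodo-5-(triisopropylsilyl)pent-2-en-4-yn-1-ol | OC/C(I)=C/C#C[Si](C(C)C)(C(C)C)C(C)C | intermediate
19 | 9-[2-(decalinyl)ethyl]-9-borabicyclo[3.3.1]nonane | CC1=C(CCB3C4CCCC3CCC4)[C@@]2(C)CCCC(C)(C)[C@@H]2CC1 | intermediate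
20 | (2E)-2-[2-(decalinyl)ethyl]-5-(triisopropylsilyl)pent-2-en-4-yn-1-ol | CC1=C(CC/C(=C\C#C[Si](C(C)C)(C(C)C)C(C)C)CO)[C@@]2(C)CCCC(C)(C)[C@@H]2CC1 | intermediate
21 | (2E)-2-[2-(decalinyl)ethyl]pent-2-en-4-yn-1-ol | CC1=C(CC/C(=C\C#C)CO)[C@@]2(C)CCCC(C)(C)[C@@H]2CC1 | intermediate
22 | 4-bromofuran-2(5H)-one | O=C1C=C(Br)CO1 | starting material
23 | 4-[(3E)-6-(decalinyl)-4-(hydroxymethyl)hex-3-en-1-yn-1-yl]furan-2(5H)-one | CC1=C(CC/C(=C\C#CC3=CC(=O)OC3)CO)[C@@]2(C)CCCC(C)(C)[C@@H]2CC1 | intermediate
24 | 4-[(1Z,3E)-6-(decalinyl)-4-(hydroxymethyl)hexa-1,3-dien-1-yl]furan-2(5H)-one (CNP0232848.4) | CC1=C(CC/C(=C\C=C/C2=CC(=O)OC2)CO)[C@@]2(C)CCCC(C)(C)[C@@H]2CC1 | target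

Total step count: 14. Longest linear sequence: 11 (steps 1 to 7 and 11 to 14).

Steps most likely to fail

Step 2.
- **What may go wrong:** The cascade may stall after ring A by proton loss from the C10 cation. The ketone oxygen may capture C10. The inner alkene may be protonated first. The pocket may discriminate poorly between the two chair-chair folds.
- **Fallback:** This replaces asymmetric catalysis by a racemic cyclization plus resolution, all known chemistry. It sets out from 4.
  - SnCl4 in CH2Cl2 at 0 °C, the established Lewis acid bicyclization of polyene beta-keto esters, should give the racemic trans-fused keto ester F1.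
  - Condensation with (R)-1-phenylethylamine (catalytic AcOH, toluene, azeotropic removal of water) converts F1 into two diastereomeric hydrogen-bonded enamino esters.
  - The (4aS,8aS,1'R) enamino ester F2 is separated by crystallisation or chromatography. Its configuration is read from an X-ray structure against the known amine centre.
  - Hydrolysis with aqueous oxalic acid in THF comes back to the route at 5.

Step 14.
- **What may go wrong:** The newly formed triene may be over-reduced. The Z geometry may erode. The Z-triene may drift thermally by sigmatropic or electrocyclic pathways during a slow heterogeneous reaction.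
- **Fallback:** This sets the Z alkene before the lactone is attached and forms C16-C17 by a different coupling. It sets out from 21 and replaces steps 13 and 14.
  - NIS with catalytic AgNO3 in acetone gives the iodoalkyne F3.
  - Diimide, generated from 2-nitrobenzenesulfonyl hydrazide and Et3N, reduces the iodoalkyne selectively to the (Z)-iodo diene F4.
  - In parallel, 22 is stannylated with Bu3SnSnBu3 and Pd(PPh3)4 to the stannyl butenolide F5.
  - Stille coupling of the two (Pd2(dba)3, AsPh3, CuI, DMF, rt) proceeds with retention of geometry and comes back to the route at 24.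

Step 11.
- **What may go wrong:** Transmetalation of the bulky homoallylic borane may be slow. Protodeboronation may compete. The iodo-enynol may undergo side reactions on zerovalent palladium.
- **Fallback:** This abandons the C12-C13 cross-coupling for a C13=C14 olefination. It sets out from borane 19.
  - NaOH/H2O2 gives the homoallylic alcohol F6.
  - I2, PPh3 and imidazole give the primary iodide F7.
  - Heating with two equivalents of ylide 15 (alkylation, then transylidation) gives the alpha-alkylated stabilised ylide F8.
  - Wittig reaction with aldehyde 14 places the ester trans to the alkynyl group and gives the (E)-enoate F9.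
  - DIBAL-H reduction comes back to the route at 20.

Further compounds
F1 | step 2 | racemic trans-fused methyl 2-hydroxy-5,5,8a-trimethyl-3,4,4a,5,6,7,8,8a-octahydronaphthalene-1-carboxylate (both enantiomers) | OC1=C(C(=O)OC)[C@@]2(C)CCCC(C)(C)[C@@H]2CC1.OC1=C(C(=O)OC)[C@]2(C)CCCC(C)(C)[C@H]2CC1
F2 | step 2 | methyl (4aS,8aS)-5,5,8a-trimethyl-2-{[(1R)-1-phenylethyl]amino}-3,4,4a,5,6,7,8,8a-octahydronaphthalene-1-carboxylate | C[C@@H](NC1=C(C(=O)OC)[C@@]2(C)CCCC(C)(C)[C@@H]2CC1)c1ccccc1
F3 | step 14 | (2E)-2-[2-(decalinyl)ethyl]-5-iodopent-2-en-4-yn-1-ol | CC1=C(CC/C(=C\C#CI)CO)[C@@]2(C)CCCC(C)(C)[C@@H]2CC1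
F4 | step 14 | (2E,4Z)-2-[2-(decalinyl)ethyl]-5-iodopenta-2,4-dien-1-ol | CC1=C(CC/C(=C\C=C/I)CO)[C@@]2(C)CCCC(C)(C)[C@@H]2CC1
F5 | step 14 | 4-(tributylstannyl)furan-2(5H)-one | CCCC[Sn](CCCC)(CCCC)C1=CC(=O)OC1
F6 | step 11 | 2-(decalinyl)ethanol | CC1=C(CCO)[C@@]2(C)CCCC(C)(C)[C@@H]2CC1
F7 | step 11 | (4aS,8aS)-1-(2-iodoethyl)-2,5,5,8a-tetramethyl-3,4,4a,5,6,7,8,8a-octahydronaphthalene | CC1=C(CCI)[C@@]2(C)CCCC(C)(C)[C@@H]2CC1
F8 | step 11 | ethyl 4-(decalinyl)-2-(triphenylphosphoranylidene)butanoate | CC1=C(CCC(C(=O)OCC)=P(c3ccccc3)(c3ccccc3)c3ccccc3)[C@@]2(C)CCCC(C)(C)[C@@H]2CC1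
F9 | step 11 | ethyl (2E)-2-[2-(decalinyl)ethyl]-5-(triisopropylsilyl)pent-2-en-4-ynoate | CC1=C(CC/C(=C\C#C[Si](C(C)C)(C(C)C)C(C)C)C(=O)OCC)[C@@]2(C)CCCC(C)(C)[C@@H]2CC1
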